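(The numbers are made up; what happens was integrated by code.)

Read the scheme, the recipes and the questions first.

    starting material + coupling partner → target (k1 = 14 /M/min)
    second substrate + coupling partner → second product (k2 = 21 /M/min)
    starting material + second substrate → cross product (k3 = 0.63 /M/min)
    target → over-reaction product (k4 = 0.050 /min)
    coupling partner → decomposed reagent (k5 = 0.016 /min)
    solid substrate ⇌ starting material, rate k6*(cs6 - [starting material]) while solid is left; crystals form when [starting material] > cs6 (cs6 = 6.2 mM, k6 = 0.24 /min)

in all of them: solid substrate 15 mM; time 25 min
- theta: coupling partner 1.80 equiv; second substrate 2.00 equiv (fed, over 5.0 min); all else is in the flask from the start; the feed brings no volume worth counting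
- alpha: coupling partner 1.80 equiv; second substrate 2.00 equiv; everything together at the start
- eta: coupling partner 1.80 equiv; second substrate 2.00 equiv (in portions, 2, over 5.0 min); first portion at the start, last at 5.0 min
- zeta: coupling partner 1.80 equiv (fed, over 5.0 min); second substrate 2.00 equiv; all else is in the flask from the start; the feed brings no volume worth counting

* the flask that comes out highest in share of target in target plus cross product, or "all alike" when all lie within 1.5 percentage points (theta / alpha / eta / zeta / all alike)
* share of target in target plus cross product at the end, theta
* share of target in target plus cross product at the end, alpha
* share of target in target plus cross product at the end, eta
* share of target in target plus cross product at the end, zeta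

- given per volume of solution although it is solid: solid substrate
- at the start none of the solid substrate is in solution
- run time (theta): 25 min

**The ratio.** Alpha starts at S = 20.0, where S is the rate of starting material into target over its rate into cross product. S equals the first constant times coupling partner, over the third constant times second substrate, so both reagents set it. Coupling partner is the limiting reagent: 1.80 equiv stands against 2.00 equiv of second substrate.

**The ceiling.** In alpha, S falls from its start and target only decays. So the share stays below 95.2%.

**Tighter.** Coupling partner lives about τ = 1.55 min, which is shorter than the dissolving time 4.17 min. So I take starting material as the filling rate times τ, 2.30 mM. Second substrate can fall to its excess, about 3.08 mM, which is a logarithmic drop of L = 2.30. Target made is then roughly k₁/k₂ times starting material times L, or 3.54 mM.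

**The bracket.** Aged over half the run, that target becomes 1.89 mM. Aged over the whole run, it becomes 1.01 mM. I estimate cross product between 0.300 mM, from the excess alone, and 0.729 mM, with the early second substrate added. So I put alpha between 58.2% and 86.3%. Eta starts at S = 40.0 and theta starts with no second substrate, so I place both above alpha.

**The forecast.** It gives 77% for theta, 69.5% for alpha, 77.5% for eta and 72% for zeta, and it names eta, noting “theta versus eta is too close to call with confidence”.

**The flasks.** Theta gives 68.8%, alpha 63.8%, eta 70.7% and zeta 67.3%, so eta is highest and alpha sits inside my bracket . In alpha, S reads 18 at 1.19 min but 0.15 at 25.0 min, with 0.151% of the coupling partner left, so starting material then forms cross product faster than target. The neighbour flask, alpha with 0.500 equiv of second substrate, starts at S = 80.0, ends at S = 3960, and gives a share of 99.7%.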